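**Strategy.** In hydroazulene numbering the C3 tertiary hydroxyl and the C4 ester oxygen are 1,3-related across the ring-fusion carbon C3a, so with C4 as a ketone the cyclopentane ring (C1, C2, C3, C3a, C8a) is an aldol product. The route therefore rests on the C3–C3a disconnection: an intramolecular, thermodynamically controlled aldol addition of an (S)-cycloheptenone carrying a 4-methyl-3-oxopentyl chain on its quaternary carbon closes the five-membered ring onto the seven-membered enone and sets C3 and C3a in one operation. The precursor's single stereocentre comes from a copper-catalysed asymmetric conjugate addition that desymmetrises 3,6-dimethylcyclohepta-2,6-dienone, made by furan [4+3] cycloaddition.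

Key step: step 7

Remark (assumption on the chemistry): the enantiomer of the chiral NHC ligand in step 4 is taken to be the one that gives (R)-10; both antipodes of the ligand are accessible, so the other one is used if the facial sense is the opposite.

**Step 1**
Reactants: 1 2,5-dimethylfuran; 2 1,1,3,3-tetrabromoacetone
Product: 4 meso-1,5-dimethyl-8-oxabicyclo[3.2.1]oct-6-en-3-one, via dibromo cycloadduct 3 (not isolated)
Conditions: Zn–Ag couple, THF, −10 °C to rt; then Zn–Cu couple, NH4Cl, MeOH, rt
Reagents that add atoms: none
Why: Noyori–Hoffmann [4+3] cycloaddition of the zinc-generated dibromo-oxyallyl cation across C2/C5 of the furan, followed by reductive removal of both C–Br bonds, should give the bridged ketone, which can only be the meso cis-dimethyl compound.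

**Step 2**
Reactants: 4 meso-1,5-dimethyl-8-oxabicyclo[3.2.1]oct-6-en-3-one
Product: 5 meso-1,5-dimethyl-8-oxabicyclo[3.2.1]octan-3-one
Conditions: H2 (1 atm), 10 % Pd/C, EtOAc, rt
Reagents that add atoms: none
Why: Heterogeneous hydrogenation of the strained cis-disubstituted bridge alkene is fast and leaves the ketone and the bridging ether untouched, installing the future C7–C8 ethylene unit.

**Step 3**
Reactants: 5 meso-1,5-dimethyl-8-oxabicyclo[3.2.1]octan-3-one
Product: 7 3,6-dimethylcyclohepta-2,6-dien-1-one, via racemic hydroxy enone 6 (not isolated)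
Conditions: p-TsOH·H2O (0.2 equiv), toluene, reflux, Dean–Stark trap
Reagents that add atoms: none
Why: Acid-catalysed retro-oxa-Michael opening of the tertiary bridging ether through the enol, then E1 dehydration of the tertiary β-hydroxy ketone with azeotropic removal of water, should drain the equilibrium to the doubly conjugated, achiral dienone.

**Step 4**
Reactants: 7 3,6-dimethylcyclohepta-2,6-dien-1-one; 8 5-bromo-2-methylpent-2-ene
Product: 10 (R)-3,6-dimethyl-6-(4-methylpent-3-en-1-yl)cyclohept-2-en-1-one, via magnesium dienolate 9 (not isolated)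
Conditions: 8, Mg, Et2O (Grignard reagent); then 7, Cu(OTf)2 (3 mol %), chiral C2-symmetric imidazolinium chloride (NHC precursor, 4 mol %), Et2O, −30 °C; 1 M aq. HCl
Reagents that add atoms: none
Why: Copper–NHC-catalysed asymmetric conjugate addition of a Grignard reagent to a β-methyl cyclic enone: 7 has a mirror plane with enantiotopic faces at each β-carbon, the chiral copper complex selects one face and so sets the quaternary centre, and the cross-conjugated magnesium dienolate 9 cannot take a second alkyl group and is protonated at C7 on work-up.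

**Step 5**
Reactants: 10 (R)-3,6-dimethyl-6-(4-methylpent-3-en-1-yl)cyclohept-2-en-1-one
Product: 11 (6S)-6-[2-(3,3-dimethyloxiran-2-yl)ethyl]-3,6-dimethylcyclohept-2-en-1-one (both epoxide epimers)
Conditions: mCPBA, NaHCO3, CH2Cl2, 0 °C
Reagents that add atoms: mCPBA, OOC(=O)c1cccc(Cl)c1
Why: Prilezhaev epoxidation is chemoselective for the electron-rich trisubstituted side-chain alkene over the electron-poor enone, and the new epoxide stereocentre is irrelevant because step 6 destroys it.

**Step 6**
Reactants: 11 (6S)-6-[2-(3,3-dimethyloxiran-2-yl)ethyl]-3,6-dimethylcyclohept-2-en-1-one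
Product: 12 (S)-3,6-dimethyl-6-(4-methyl-3-oxopentyl)cyclohept-2-en-1-one
Conditions: BF3·OEt2 (0.3 equiv), CH2Cl2, −78 to −20 °C
Reagents that add atoms: none
Why: Meinwald rearrangement, in which Lewis-acid opening at the tertiary epoxide carbon and a 1,2-hydride shift from the adjacent CH give the isopropyl ketone without touching the quaternary centre.

**Step 7**
Reactants: 12 (S)-3,6-dimethyl-6-(4-methyl-3-oxopentyl)cyclohept-2-en-1-one
Product: 13 (3R,3aR,8aS)-3-hydroxy-6,8a-dimethyl-3-(propan-2-yl)-2,3,3a,7,8,8a-hexahydroazulen-4(1H)-one (trans-fused ketol)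
Conditions: KOt-Bu (0.3 equiv), t-BuOH/THF (1:1), 0 °C to rt; AcOH/pH 7 buffer quench
Reagents that add atoms: none
Why: Mechanism: KOt-Bu reversibly deprotonates 12, and the cross-conjugated enolate at C7 (the future C3a) adds to the side-chain isopropyl ketone carbonyl (the future C3), after which the tertiary alkoxide is protonated by t-BuOH. The closest known reaction type is the thermodynamically controlled intramolecular ketone–ketone aldol addition of a 1,6-diketone to a 2-acylcyclopentanol. One ring is closed, the cyclopentane C1–C2–C3–C3a–C8a, in the 5-(enolexo)-exo-trig mode. C3a is set by the expected thermodynamic preference of the hydroazulen-4-one for the trans ring fusion (C3a–H anti to the C8a methyl), reached by enolisation and retro-aldol/aldol equilibration because kinetic closure is expected to favour the cis-fused ketol; C3 is set relative to C3a by the chelated or hydrogen-bonded arrangement that keeps the hydroxyl cis to the C4 carbonyl on the cyclopentane and puts the isopropyl group on the face of the small C3a hydrogen, remote from C4. The step needs regioselectivity among four enolisable sites, secured because only the C7 enolate has a five-membered closure that keeps the enone conjugation (the side-chain enolate could only give a bridged ketol that loses it and stays reversible), and it needs arrest at the ketol, secured by substoichiometric base, low temperature and a buffered quench before β-elimination of the tertiary hydroxyl or Michael closure onto the enone β-carbon can compete.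

**Step 8**
Reactants: 13 (3R,3aR,8aS)-3-hydroxy-6,8a-dimethyl-3-(propan-2-yl)-2,3,3a,7,8,8a-hexahydroazulen-4(1H)-one
Product: 14 (3R,3aS,4S,8aS)-6,8a-dimethyl-3-(propan-2-yl)-1,2,3,3a,4,7,8,8a-octahydroazulene-3,4-diol
Conditions: Me4NBH(OAc)3, MeCN/AcOH (1:1), −20 to 0 °C
Reagents that add atoms: none
Why: Saksena–Evans directed reduction, in which the C3 tertiary hydroxyl exchanges onto boron and delivers hydride intramolecularly to the face of the C4 carbonyl on which it sits (β), giving 1,2-reduction of the enone to the 1,3-anti diol with the C4 hydroxyl α (4S).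

**Step 9**
Reactants: 14 (3R,3aS,4S,8aS)-6,8a-dimethyl-3-(propan-2-yl)-1,2,3,3a,4,7,8,8a-octahydroazulene-3,4-diol; 15 4-acetoxybenzoic acid
Product: 16 (3R,3aS,4S,8aS)-3-hydroxy-6,8a-dimethyl-3-(propan-2-yl)-1,2,3,3a,4,7,8,8a-octahydroazulen-4-yl 4-(acetyloxy)benzoate
Conditions: DCC, DMAP (0.2 equiv), CH2Cl2, 0 °C to rt
Reagents that add atoms: none
Why: Steglich esterification acylates only the secondary allylic C4 hydroxyl with retention at C4, the tertiary C3 hydroxyl being too hindered to react.

**Step 10**
Reactants: 16 (3R,3aS,4S,8aS)-3-hydroxy-6,8a-dimethyl-3-(propan-2-yl)-1,2,3,3a,4,7,8,8a-octahydroazulen-4-yl 4-(acetyloxy)benzoate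
Product: 17 (3R,3aS,4S,8aS)-3-hydroxy-6,8a-dimethyl-3-(propan-2-yl)-1,2,3,3a,4,7,8,8a-octahydroazulen-4-yl 4-hydroxybenzoate (target)
Conditions: pyrrolidine (3 equiv), CH2Cl2, 0 °C to rt
Reagents that add atoms: none
Why: Aminolysis of the phenolic acetate by pyrrolidine is much faster than attack on the hindered secondary alkyl benzoate, so the phenol should be freed without touching the C4 ester, the tertiary alcohol or the alkene.

**Compound list**

1 | 2,5-dimethylfuran | Cc1ccc(C)o1 | starting material
2 | 1,1,3,3-tetrabromoacetone | BrC(Br)C(=O)C(Br)Br | starting material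
3 | 2,4-dibromo-1,5-dimethyl-8-oxabicyclo[3.2.1]oct-6-en-3-one (dibromo cycloadduct, mixture of bromide epimers) | C[C@]12C=C[C@](C)(O1)C(Br)C(=O)C2Br | intermediate (not isolated)
4 | meso-(1R,5S)-1,5-dimethyl-8-oxabicyclo[3.2.1]oct-6-en-3-one | C[C@]12C=C[C@](C)(O1)CC(=O)C2 | intermediate
5 | meso-(1R,5S)-1,5-dimethyl-8-oxabicyclo[3.2.1]octan-3-one | C[C@]12CC[C@](C)(O1)CC(=O)C2 | intermediate
6 | 6-hydroxy-3,6-dimethylcyclohept-2-en-1-one (racemic hydroxy enone) | CC1=CC(=O)CC(C)(O)CC1 | intermediate (not isolated)
7 | 3,6-dimethylcyclohepta-2,6-dien-1-one | CC1=CC(=O)C=C(C)CC1 | intermediate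
8 | 5-bromo-2-methylpent-2-ene | CC(C)=CCCBr | starting material
9 | bromomagnesium dienolate of 10 (enolate C1=C7, R at the quaternary carbon) | CC1=CC(O[Mg]Br)=C[C@@](C)(CC1)CCC=C(C)C | intermediate (not isolated)
10 | (R)-3,6-dimethyl-6-(4-methylpent-3-en-1-yl)cyclohept-2-en-1-one | CC1=CC(=O)C[C@@](C)(CC1)CCC=C(C)C | intermediate
11 | (6S)-6-[2-(3,3-dimethyloxiran-2-yl)ethyl]-3,6-dimethylcyclohept-2-en-1-one (both epoxide epimers) | CC1=CC(=O)C[C@@](C)(CC1)CCC1OC1(C)C | intermediate
12 | (S)-3,6-dimethyl-6-(4-methyl-3-oxopentyl)cyclohept-2-en-1-one | CC1=CC(=O)C[C@@](C)(CC1)CCC(=O)C(C)C | intermediate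
13 | (3R,3aR,8aS)-3-hydroxy-6,8a-dimethyl-3-(propan-2-yl)-2,3,3a,7,8,8a-hexahydroazulen-4(1H)-one | CC1=CC(=O)[C@@H]2[C@@](C)(CC1)CC[C@@]2(O)C(C)C | intermediate
14 | (3R,3aS,4S,8aS)-6,8a-dimethyl-3-(propan-2-yl)-1,2,3,3a,4,7,8,8a-octahydroazulene-3,4-diol | CC1=C[C@H](O)[C@@H]2[C@@](C)(CC1)CC[C@@]2(O)C(C)C | intermediate
15 | 4-acetoxybenzoic acid | CC(=O)Oc1ccc(cc1)C(O)=O | starting material
16 | (3R,3aS,4S,8aS)-3-hydroxy-6,8a-dimethyl-3-(propan-2-yl)-1,2,3,3a,4,7,8,8a-octahydroazulen-4-yl 4-(acetyloxy)benzoate | CC1=C[C@H](OC(=O)c2ccc(OC(C)=O)cc2)[C@@H]2[C@@](C)(CC1)CC[C@@]2(O)C(C)C | intermediate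
17 | (3R,3aS,4S,8aS)-3-hydroxy-6,8a-dimethyl-3-(propan-2-yl)-1,2,3,3a,4,7,8,8a-octahydroazulen-4-yl 4-hydroxybenzoate | CC1=C[C@H](OC(=O)c2ccc(O)cc2)[C@@H]2[C@@](C)(CC1)CC[C@@]2(O)C(C)C | target

**Totals.** Total step count: 10. Longest linear sequence: 10 steps (1 and 2 to 17).

**Steps most likely to fail**

Step 7 (key aldol). The equilibrating base does not confine the enolate to C7. The side-chain enolate may drain the mixture by Michael closure onto the enone β-carbon, the ketol may be lost by β-elimination, or the equilibrium may stop short of the trans-fused ketol. The fallback sets out from dienolate 9 (made from 7 as in step 4) and returns at 13. Dienolate 9 is quenched in the flask with N-bromosuccinimide to give (6R)-7-bromo-3,6-dimethyl-6-(4-methylpent-3-en-1-yl)cyclohept-2-en-1-one F1. Epoxidation as in step 5 gives (6S)-7-bromo-6-[2-(3,3-dimethyloxiran-2-yl)ethyl]-3,6-dimethylcyclohept-2-en-1-one F2, and BF3·OEt2 rearrangement as in step 6 gives (6S)-7-bromo-3,6-dimethyl-6-(4-methyl-3-oxopentyl)cyclohept-2-en-1-one F3. SmI2 (2.2 equiv, THF, −78 °C) then reduces only the C–Br bond. The trivalent samarium enolate, regiodefined at C7, closes onto the side-chain ketone through a chelated Reformatsky-type transition state with no free alkoxide present. Warming the samarium aldolate before the quench should allow the retro-aldol equilibration towards the trans-fused ketol 13.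

Step 4 (asymmetric conjugate addition). The homoprenyl Grignard reagent may add with poor facial discrimination, or in 1,2-fashion, at the hindered β-carbon of the seven-membered dienone. The fallback sets out from 7 and returns at 10. The quaternary centre is set with but-3-enylmagnesium bromide, a nucleophile with strong precedent in this copper–NHC addition, giving (R)-6-(but-3-en-1-yl)-3,6-dimethylcyclohept-2-en-1-one F4. Cross-metathesis of its terminal alkene with 2-methylbut-2-ene (second-generation Grubbs catalyst, CH2Cl2, 40 °C) then builds the trisubstituted side-chain alkene of 10, the enone alkene being inert.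

Step 3 (ring opening and dehydration). Under hot acid the cross-conjugated dienone may isomerise by double-bond migration or oligomerise. The fallback sets out from 5 and returns at 7 under non-acidic conditions. Soft enolisation with TMSOTf/Et3N (CH2Cl2, 0 °C) triggers β-elimination of the silyl-activated bridging ether and, after aqueous work-up, gives 3,6-dimethyl-6-[(trimethylsilyl)oxy]cyclohept-2-en-1-one F5. DBU (toluene, rt to 60 °C) then expels trimethylsilanolate by E1cB elimination to give 7.

**Further compounds**

F1 | step 7 | (6R)-7-bromo-3,6-dimethyl-6-(4-methylpent-3-en-1-yl)cyclohept-2-en-1-one (both C7 epimers) | CC1=CC(=O)C(Br)[C@@](C)(CC1)CCC=C(C)C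
F2 | step 7 | (6S)-7-bromo-6-[2-(3,3-dimethyloxiran-2-yl)ethyl]-3,6-dimethylcyclohept-2-en-1-one (epimer mixture) | CC1=CC(=O)C(Br)[C@@](C)(CC1)CCC1OC1(C)C
F3 | step 7 | (6S)-7-bromo-3,6-dimethyl-6-(4-methyl-3-oxopentyl)cyclohept-2-en-1-one (both C7 epimers) | CC1=CC(=O)C(Br)[C@@](C)(CC1)CCC(=O)C(C)C
F4 | step 4 | (R)-6-(but-3-en-1-yl)-3,6-dimethylcyclohept-2-en-1-one | CC1=CC(=O)C[C@@](C)(CC1)CCC=C
F5 | step 3 | 3,6-dimethyl-6-[(trimethylsilyl)oxy]cyclohept-2-en-1-one (racemic) | CC1=CC(=O)CC(C)(O[Si](C)(C)C)CC1
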